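**Retrosynthetic overview**

1. Target ⇒ (13E)-8,15-diol (selective O-acetylation) ⇒ terminal alkyne at C13 (Zr-catalysed methylalumination, then CH2O, fixes 13E) ⇒ δ-lactone between C13 and the C8 oxygen.
2. δ-Lactone ⇒ 8(17)-ene acid: iodolactonization from the C9 chain delivers the C8 oxygen cis to that chain ⇒ 8-keto ester.
3. C9–C11 bond: Mukaiyama–Michael addition of the Δ8(9) silyl enol ether of the cis-decalone to methyl acrylate (fragment union, sets C9); the enol ether comes from Me2CuLi addition to a bicyclic enone (C10 methyl, cis ring fusion).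
4. Ring B (formed second) ⇒ aldol condensation of an (R)-1,5-diketone; ring A (formed first) ⇒ allylation and ring-closing metathesis.
5. C5 stereocentre ⇒ amine-catalysed Michael addition of 3,3-dimethylpent-4-enal to methyl vinyl ketone.

Assumption: labdane numbering (C1–C20) is used for atom labels, and the SMILES is read literally as (5R,8S,9R,10S), i.e. a cis-fused decalin with H-5, CH3-20, C-11 and 8-OH all on one face (β).

**Route**

Step 1
Reactants: 1 methyl 3,3-dimethylpent-4-enoate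
Product: 2 3,3-dimethylpent-4-enal
Conditions: i-Bu2AlH (1.05 equiv), CH2Cl2, −78 °C; MeOH quench, aq. KNaC4H4O6
Reagents that add atoms: none
Why: Partial hydride reduction of an ester, where the aluminium hemiacetal of this β-quaternary ester survives at −78 °C and gives the aldehyde only on work-up.

Step 2
Reactants: 2 3,3-dimethylpent-4-enal; 3 but-3-en-2-one
Product: 4 (2R)-2-(2-methylbut-3-en-2-yl)-5-oxohexanal
Conditions: (R)-2-[diphenyl(trimethylsilyloxy)methyl]pyrrolidine (10 mol %), ethyl 3,4-dihydroxybenzoate (20 mol %), neat, 4 °C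
Reagents that add atoms: none
Why: Enamine-catalysed intermolecular Michael addition in which the (E)-enamine is attacked on the face away from the diaryl(silyloxy)methyl group, setting C5 as R.

Step 3
Reactants: 4 (2R)-2-(2-methylbut-3-en-2-yl)-5-oxohexanal
Product: 5 (5R,6RS)-6-hydroxy-5-(2-methylbut-3-en-2-yl)non-8-en-2-one
Conditions: allylboronic acid pinacol ester (1.2 equiv), CH2Cl2, 25 °C; aq. NaHCO3
Reagents that add atoms: allylboronic acid pinacol ester, C=CCB1OC(C)(C)C(C)(C)O1
Why: Carbonyl allylboration through a closed six-membered transition state is selective for the aldehyde over the methyl ketone, and the new carbinol centre (a mixture) is erased in step 6.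

Step 4
Reactants: 5 (5R,6RS)-6-hydroxy-5-(2-methylbut-3-en-2-yl)non-8-en-2-one
Product: 6 4-[(1R,6RS)-6-hydroxy-2,2-dimethylcyclohex-3-en-1-yl]butan-2-one
Conditions: second-generation Grubbs catalyst (5 mol %), CH2Cl2, 40 °C
Reagents that add atoms: none
Why: Ring-closing metathesis of the two terminal vinyl groups closes ring A with loss of ethene, helped by the gem-dimethyl group, and does not touch C5.

Step 5
Reactants: 6 4-[(1R,6RS)-6-hydroxy-2,2-dimethylcyclohex-3-en-1-yl]butan-2-one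
Product: 7 4-[(1R,6RS)-6-hydroxy-2,2-dimethylcyclohexyl]butan-2-one
Conditions: H2 (1 atm), Pd/C, EtOAc, 25 °C
Reagents that add atoms: none
Why: Heterogeneous catalytic hydrogenation saturates the ring olefin and leaves the ketone and alcohol unchanged.

Step 6
Reactants: 7 4-[(1R,6RS)-6-hydroxy-2,2-dimethylcyclohexyl]butan-2-one
Product: 8 (2R)-3,3-dimethyl-2-(3-oxobutyl)cyclohexan-1-one
Conditions: Dess–Martin periodinane (1.3 equiv), CH2Cl2, 25 °C
Reagents that add atoms: none
Why: Dess–Martin oxidation of the secondary alcohol under neutral conditions gives the 1,5-diketone without epimerising the adjacent C5 centre.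

Step 7
Reactants: 8 (2R)-3,3-dimethyl-2-(3-oxobutyl)cyclohexan-1-one
Product: 10 (4aR)-5,5-dimethyl-4,4a,5,6,7,8-hexahydronaphthalen-2(3H)-one, via ketol 9 (not isolated)
Conditions: KOH (1 equiv), MeOH, 25 → 45 °C
Reagents that add atoms: none
Why: Intramolecular aldol condensation (the ring-closing half of a Robinson annulation) forms ring B, and C5 survives because its proton, flanked by the gem-dimethyl carbon, enolises far more slowly than the methyl ketone.

Step 8
Reactants: 10 (4aR)-5,5-dimethyl-4,4a,5,6,7,8-hexahydronaphthalen-2(3H)-one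
Product: 12 trimethyl{[(4aR,8aS)-5,5,8a-trimethyl-3,4,4a,5,6,7,8,8a-octahydronaphthalen-2-yl]oxy}silane, via lithium enolate 11 (not isolated)
Conditions: Me2CuLi (from MeLi, CuI; 1.5 equiv), Et2O, −78 → 0 °C; then Me3SiCl, Et3N, −78 → 25 °C
Reagents that add atoms: lithium dimethylcuprate, [Li+].C[Cu-]C; chlorotrimethylsilane, C[Si](C)(C)Cl
Why: Gilman cuprate conjugate addition places the C10 methyl syn to H-5 (cis ring fusion) because the other face of C10 is blocked by the axial C4 methyl that sits 1,3 to it, and silylation traps the enolate regiospecifically at C8/C9.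

Step 9
Reactants: 12 trimethyl{[(4aR,8aS)-5,5,8a-trimethyl-3,4,4a,5,6,7,8,8a-octahydronaphthalen-2-yl]oxy}silane; 13 methyl prop-2-enoate
Product: 14 methyl 3-[(1R,4aR,8aS)-5,5,8a-trimethyl-2-oxodecahydronaphthalen-1-yl]propanoate
Conditions: TiCl4 (1.1 equiv), CH2Cl2, −78 °C; aq. NaHCO3
Reagents that add atoms: none
Why: Intermolecular Mukaiyama–Michael addition forms C9–C11, with the acrylate attacked axially on the convex β-face of the cis-decalin enol ether (anti to the axial C1–C10 bond, away from ring A), so the new chain is cis to CH3-20 and H-5.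

Step 10
Reactants: 14 methyl 3-[(1R,4aR,8aS)-5,5,8a-trimethyl-2-oxodecahydronaphthalen-1-yl]propanoate
Product: 15 methyl 3-[(1S,4aR,8aS)-5,5,8a-trimethyl-2-methylidenedecahydronaphthalen-1-yl]propanoate
Conditions: Zn, CH2Br2, TiCl4, THF, 0 → 25 °C
Reagents that add atoms: dibromomethane, BrCBr
Why: Lombardo (Takai-type) methylenation is non-basic, so the hindered ketone is converted without epimerising C9 and the ester is untouched (the C9 descriptor changes to S only through a priority switch).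

Step 11
Reactants: 15 methyl 3-[(1S,4aR,8aS)-5,5,8a-trimethyl-2-methylidenedecahydronaphthalen-1-yl]propanoate
Product: 16 3-[(1S,4aR,8aS)-5,5,8a-trimethyl-2-methylidenedecahydronaphthalen-1-yl]propanoic acid
Conditions: LiOH, THF–MeOH–H2O, 25 °C; then 1 M HCl
Reagents that add atoms: lithium hydroxide, [Li+].[OH-]
Why: Ester saponification, with no epimerisable centre left next to a carbonyl.

Step 12
Reactants: 16 3-[(1S,4aR,8aS)-5,5,8a-trimethyl-2-methylidenedecahydronaphthalen-1-yl]propanoic acid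
Product: 17 (4aS,6aR,10aS,10bR)-4a-(iodomethyl)-7,7,10a-trimethyldodecahydro-3H-benzo[f]chromen-3-one
Conditions: I2 (3 equiv), NaHCO3, MeCN–H2O, 0 °C, dark
Reagents that add atoms: iodine, II
Why: Kinetic 6-exo iodolactonization in which the carboxylate on the axial β chain at C9 can only reach the β (equatorial) side of C8 (a trans-diaxial fused lactone cannot form), so C8–O is cis to the C9 chain and the CH2I group is α.

Step 13
Reactants: 17 (4aS,6aR,10aS,10bR)-4a-(iodomethyl)-7,7,10a-trimethyldodecahydro-3H-benzo[f]chromen-3-one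
Product: 18 (4aS,6aR,10aS,10bR)-4a,7,7,10a-tetramethyldodecahydro-3H-benzo[f]chromen-3-one
Conditions: Bu3SnH (2 equiv, 0.3 M), AIBN (cat.), toluene, 80 °C
Reagents that add atoms: none
Why: Radical dehalogenation turns CH2I into CH3-17, and a high stannane concentration outruns a 1,2-acyloxy shift of the β-(acyloxy)alkyl radical.

Step 14
Reactants: 18 (4aS,6aR,10aS,10bR)-4a,7,7,10a-tetramethyldodecahydro-3H-benzo[f]chromen-3-one
Product: 19 (3RS,4aS,6aR,10aS,10bR)-4a,7,7,10a-tetramethyldodecahydro-1H-benzo[f]chromen-3-ol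
Conditions: i-Bu2AlH (1.1 equiv), CH2Cl2, −78 °C; aq. KNaC4H4O6
Reagents that add atoms: none
Why: Partial reduction of a lactone to the lactol, which is in equilibrium with its open hydroxy aldehyde form.

Step 15
Reactants: 19 (3RS,4aS,6aR,10aS,10bR)-4a,7,7,10a-tetramethyldodecahydro-1H-benzo[f]chromen-3-ol
Product: 20 (1R,2S,4aR,8aS)-1-(but-3-yn-1-yl)-2,5,5,8a-tetramethyldecahydronaphthalen-2-ol
Conditions: dimethyl (1-diazo-2-oxopropyl)phosphonate (1.5 equiv), K2CO3, MeOH, 0 → 25 °C
Reagents that add atoms: dimethyl (1-diazo-2-oxopropyl)phosphonate, COP(=O)(OC)C(=[N+]=[N-])C(C)=O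
Why: Ohira–Bestmann (Seyferth–Gilbert) homologation of the open aldehyde form gives the terminal alkyne under mild base that leaves the tertiary alcohol and all stereocentres untouched.

Step 16
Reactants: 20 (1R,2S,4aR,8aS)-1-(but-3-yn-1-yl)-2,5,5,8a-tetramethyldecahydronaphthalen-2-ol
Product: 23 (1R,2S,4aR,8aS)-1-[(3E)-5-hydroxy-3-methylpent-3-en-1-yl]-2,5,5,8a-tetramethyldecahydronaphthalen-2-ol, via alkenylalane 21 (not isolated), via lithium aluminate 22 (not isolated)
Conditions: Me3Al (3 equiv), Cp2ZrCl2 (0.5 equiv), CH2Cl2, 0 → 25 °C; n-BuLi, THF, −78 °C; (CH2O)n, −78 → 25 °C; aq. HCl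
Reagents that add atoms: trimethylaluminium, C[Al](C)C; paraformaldehyde (formaldehyde), C=O
Why: Negishi zirconium-catalysed carboalumination adds CH3 and Al syn across the terminal alkyne (methyl on the internal carbon), and trapping the aluminate with formaldehyde retains the geometry to give the 13E allylic alcohol.

Step 17
Reactants: 23 (1R,2S,4aR,8aS)-1-[(3E)-5-hydroxy-3-methylpent-3-en-1-yl]-2,5,5,8a-tetramethyldecahydronaphthalen-2-ol
Product: 24 (2E)-5-[(1R,2S,4aR,8aS)-2-hydroxy-2,5,5,8a-tetramethyldecahydronaphthalen-1-yl]-3-methylpent-2-en-1-yl acetate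
Conditions: Ac2O (1.2 equiv), pyridine, CH2Cl2, 0 → 25 °C
Reagents that add atoms: acetic anhydride, CC(=O)OC(C)=O
Why: O-Acylation is selective for the primary allylic alcohol because the hindered tertiary 8-OH does not react without forcing conditions.

**Compound list**

1 | methyl 3,3-dimethylpent-4-enoate | COC(=O)CC(C)(C)C=C | starting material
2 | 3,3-dimethylpent-4-enal | O=CCC(C)(C)C=C | intermediate
3 | but-3-en-2-one (methyl vinyl ketone) | CC(=O)C=C | starting material
4 | (2R)-2-(2-methylbut-3-en-2-yl)-5-oxohexanal | CC(=O)CC[C@@H](C=O)C(C)(C)C=C | intermediate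
5 | (5R,6RS)-6-hydroxy-5-(2-methylbut-3-en-2-yl)non-8-en-2-one (carbinol epimers) | CC(=O)CC[C@@H](C(O)CC=C)C(C)(C)C=C | intermediate
6 | 4-[(1R,6RS)-6-hydroxy-2,2-dimethylcyclohex-3-en-1-yl]butan-2-one | CC(=O)CC[C@H]1C(O)CC=CC1(C)C | intermediate
7 | 4-[(1R,6RS)-6-hydroxy-2,2-dimethylcyclohexyl]butan-2-one | CC(=O)CC[C@H]1C(O)CCCC1(C)C | intermediate
8 | (2R)-3,3-dimethyl-2-(3-oxobutyl)cyclohexan-1-one | CC(=O)CC[C@H]1C(=O)CCCC1(C)C | intermediate
9 | (4aR,8aS)-8a-hydroxy-5,5-dimethyloctahydronaphthalen-2(1H)-one (cis-fused ketol, not isolated) | O=C1C[C@@]2(O)CCCC(C)(C)[C@H]2CC1 | intermediate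
10 | (4aR)-5,5-dimethyl-4,4a,5,6,7,8-hexahydronaphthalen-2(3H)-one | O=C1C=C2CCCC(C)(C)[C@H]2CC1 | intermediate
11 | lithium (4aR,8aS)-5,5,8a-trimethyl-3,4,4a,5,6,7,8,8a-octahydronaphthalen-2-olate (cis-fused, not isolated) | [Li+].[O-]C1=C[C@@]2(C)CCCC(C)(C)[C@H]2CC1 | intermediate
12 | trimethyl{[(4aR,8aS)-5,5,8a-trimethyl-3,4,4a,5,6,7,8,8a-octahydronaphthalen-2-yl]oxy}silane (cis-fused) | C[Si](C)(C)OC1=C[C@@]2(C)CCCC(C)(C)[C@H]2CC1 | intermediate
13 | methyl prop-2-enoate (methyl acrylate) | COC(=O)C=C | starting material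
14 | methyl 3-[(1R,4aR,8aS)-5,5,8a-trimethyl-2-oxodecahydronaphthalen-1-yl]propanoate (C9 chain cis to CH3-20 and H-5) | COC(=O)CC[C@@H]1[C@@]2(C)CCCC(C)(C)[C@H]2CCC1=O | intermediate
15 | methyl 3-[(1S,4aR,8aS)-5,5,8a-trimethyl-2-methylidenedecahydronaphthalen-1-yl]propanoate | COC(=O)CC[C@@H]1[C@@]2(C)CCCC(C)(C)[C@H]2CCC1=C | intermediate
16 | 3-[(1S,4aR,8aS)-5,5,8a-trimethyl-2-methylidenedecahydronaphthalen-1-yl]propanoic acid | OC(=O)CC[C@@H]1[C@@]2(C)CCCC(C)(C)[C@H]2CCC1=C | intermediate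
17 | (4aS,6aR,10aS,10bR)-4a-(iodomethyl)-7,7,10a-trimethyldodecahydro-3H-benzo[f]chromen-3-one | O=C1CC[C@@H]2[C@@]3(C)CCCC(C)(C)[C@H]3CC[C@]2(CI)O1 | intermediate
18 | (4aS,6aR,10aS,10bR)-4a,7,7,10a-tetramethyldodecahydro-3H-benzo[f]chromen-3-one | O=C1CC[C@@H]2[C@@]3(C)CCCC(C)(C)[C@H]3CC[C@]2(C)O1 | intermediate
19 | (3RS,4aS,6aR,10aS,10bR)-4a,7,7,10a-tetramethyldodecahydro-1H-benzo[f]chromen-3-ol (lactol, anomers) | OC1CC[C@@H]2[C@@]3(C)CCCC(C)(C)[C@H]3CC[C@]2(C)O1 | intermediate
20 | (1R,2S,4aR,8aS)-1-(but-3-yn-1-yl)-2,5,5,8a-tetramethyldecahydronaphthalen-2-ol | C#CCC[C@@H]1[C@@]2(C)CCCC(C)(C)[C@H]2CC[C@]1(C)O | intermediate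
21 | (E)-alkenyl(dimethyl)alane of 20 with CH3 on C13 and the 8-O bound to AlMe2 (not isolated) | C[Al](C)/C=C(\C)CC[C@@H]1[C@@]2(C)CCCC(C)(C)[C@H]2CC[C@]1(C)O[Al](C)C | intermediate
22 | lithium butyl(dimethyl)[(E)-alkenyl]aluminate derived from 21 (not isolated) | [Li+].CCCC[Al-](C)(C)/C=C(\C)CC[C@@H]1[C@@]2(C)CCCC(C)(C)[C@H]2CC[C@]1(C)O[Al](C)C | intermediate
23 | (1R,2S,4aR,8aS)-1-[(3E)-5-hydroxy-3-methylpent-3-en-1-yl]-2,5,5,8a-tetramethyldecahydronaphthalen-2-ol | OC/C=C(\C)CC[C@@H]1[C@@]2(C)CCCC(C)(C)[C@H]2CC[C@]1(C)O | intermediate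
24 | (2E)-5-[(1R,2S,4aR,8aS)-2-hydroxy-2,5,5,8a-tetramethyldecahydronaphthalen-1-yl]-3-methylpent-2-en-1-yl acetate (CNP0268033.2) | CC(=O)OC/C=C(\C)CC[C@@H]1[C@@]2(C)CCCC(C)(C)[C@H]2CC[C@]1(C)O | target

**Step count and risks**

Total step count: 17. Longest linear sequence: 17 steps (1 → 24).

The three steps most likely to fail:

Step 2 (enamine Michael addition of an aldehyde whose α-carbon is neopentyl-like; slow turnover or eroded ee). Fallback, setting out from 2 and returning at 4: 2 is condensed with (S)-1-amino-2-(methoxymethyl)pyrrolidine to give the (E)-hydrazone F1. Deprotonation with LiN(i-Pr)2 in THF at 0 °C and alkylation with 2-(2-bromoethyl)-2-methyl-1,3-dioxolane at −100 → 25 °C gives the alkylated hydrazone F2, in which the auxiliary controls the new C5 centre (R). Two-phase aqueous oxalic acid/Et2O cleaves the hydrazone without racemisation to the aldehyde ketal F3, and pyridinium p-toluenesulfonate in wet acetone removes the dioxolane to give 4.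

Step 9 (Mukaiyama–Michael addition of a hindered enol silane, next to a quaternary carbon, to a weak acceptor). Fallback, setting out from 12 and returning at 16: 12 is cleaved with MeLi (THF, 0 °C) to the regiodefined lithium enolate, which is alkylated with allyl bromide on the same convex β-face to give the allyl ketone F4. Lombardo methylenation (Zn, CH2Br2, TiCl4) gives the diene F5. 9-BBN, then H2O2/NaOH, hydroborates the unhindered monosubstituted vinyl group selectively to give the primary alcohol F6. TEMPO/PhI(OAc)2 in MeCN–H2O oxidises it to acid 16.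

Step 16 (carboalumination and formaldehyde trapping in the presence of a free tertiary aluminium alkoxide). Fallback, setting out from 18 and returning at 23: lactone 18 is treated with MeLi (1.05 equiv, THF, −78 °C) to give the hydroxy methyl ketone F7, which is in equilibrium with its cyclic hemiketal. Horner–Wadsworth–Emmons olefination with triethyl phosphonoacetate/NaH (THF, reflux) gives the (E)-enoate F8 after chromatographic removal of the minor (Z)-isomer. i-Bu2AlH (CH2Cl2, −78 → 0 °C) reduces the ester to diol 23.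

**Further compounds**

F1 | step 2 | (2S)-N-[(1E)-3,3-dimethylpent-4-en-1-ylidene]-2-(methoxymethyl)pyrrolidin-1-amine | COC[C@@H]1CCCN1/N=C/CC(C)(C)C=C
F2 | step 2 | (2S)-2-(methoxymethyl)-N-[(1E,2R)-2-(2-methylbut-3-en-2-yl)-4-(2-methyl-1,3-dioxolan-2-yl)butylidene]pyrrolidin-1-amine | COC[C@@H]1CCCN1/N=C/[C@H](CCC2(C)OCCO2)C(C)(C)C=C
F3 | step 2 | (2R)-2-(2-methylbut-3-en-2-yl)-4-(2-methyl-1,3-dioxolan-2-yl)butanal | O=C[C@H](CCC1(C)OCCO1)C(C)(C)C=C
F4 | step 9 | (1R,4aR,8aS)-5,5,8a-trimethyl-1-(prop-2-en-1-yl)octahydronaphthalen-2(1H)-one | C=CC[C@@H]1[C@@]2(C)CCCC(C)(C)[C@H]2CCC1=O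
F5 | step 9 | (1S,4aR,8aS)-5,5,8a-trimethyl-2-methylidene-1-(prop-2-en-1-yl)decahydronaphthalene | C=CC[C@@H]1[C@@]2(C)CCCC(C)(C)[C@H]2CCC1=C
F6 | step 9 | 3-[(1S,4aR,8aS)-5,5,8a-trimethyl-2-methylidenedecahydronaphthalen-1-yl]propan-1-ol | OCCC[C@@H]1[C@@]2(C)CCCC(C)(C)[C@H]2CCC1=C
F7 | step 16 | 4-[(1R,2S,4aR,8aS)-2-hydroxy-2,5,5,8a-tetramethyldecahydronaphthalen-1-yl]butan-2-one | CC(=O)CC[C@@H]1[C@@]2(C)CCCC(C)(C)[C@H]2CC[C@]1(C)O
F8 | step 16 | ethyl (2E)-5-[(1R,2S,4aR,8aS)-2-hydroxy-2,5,5,8a-tetramethyldecahydronaphthalen-1-yl]-3-methylpent-2-enoate | CCOC(=O)/C=C(\C)CC[C@@H]1[C@@]2(C)CCCC(C)(C)[C@H]2CC[C@]1(C)O
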